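**Retrosynthetic overview** (ring A = 1,2-dioxane O1–O2–C3–C4–C5–C6; side chain C7 to C16 counted from C6, phenyl on C16)
- Ring A is the only ring and is closed last: the C6 hydroperoxide adds to the C3 ketone (O2–C3) once the C4=C5 bond of an E-enone has been reduced by an ene-reductase, which sets C4.
- C4–C5 comes from Horner–Wadsworth–Emmons olefination of a C5 aldehyde; the C6–O1 bond comes from perhydrolysis, with inversion, of a 2-methyl-2-alkyloxirane that descends from Sharpless epoxidation of a 2-substituted allyl alcohol.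
- The strategy rests on C8, the lone CH(CH3) stereocentre of the side chain, lying between the C7 methylene on ring carbon C6 and the unbranched C9–C14 chain. This is the pattern left by methylmetalation of a terminal alkene, so C8–CH3 and C6–C7 are disconnected together.
- The two bonds are made in one flask from (Z)-1-phenyldeca-1,9-diene, Al(CH3)3 and a 2-bromoallyl silyl ether; the diene comes from a Z-selective Wittig reaction.

Key step: step 4

Assumption: the (−)-zirconocene is taken to give the (2R)-2-methylalkyl metal from an unbranched 1-alkene (its antipode would be used otherwise), and the enzyme of step 15 is the member of an ene-reductase panel that protonates C4 to the (R) configuration.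

**Step 1**
Reactants: 1 9-bromonon-1-ene; 2 triphenylphosphine
Product: 3 (non-8-en-1-yl)triphenylphosphonium bromide
Conditions: MeCN, reflux
Reagents that add atoms: none
Why: SN2 quaternisation of the primary bromide by the phosphine (phosphonium salt formation) should proceed cleanly, the terminal alkene being inert.

**Step 2**
Reactants: 3 (non-8-en-1-yl)triphenylphosphonium bromide; 4 benzaldehyde
Product: 6 (Z)-1-phenyldeca-1,9-diene, via phosphorus ylide 5 (not isolated)
Conditions: NaN(SiMe3)2, THF, −78 °C; then 4, −78 °C to rt; AgNO3-impregnated silica to remove the minor E isomer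
Reagents that add atoms: none
Why: Wittig olefination of a non-stabilised ylide with an aryl aldehyde under lithium-free conditions is kinetically controlled through the cis-oxaphosphetane and should give mainly the Z-styrene.

**Step 3**
Reactants: 7 2-bromoprop-2-en-1-ol
Product: 8 (2-bromoallyloxy)(tert-butyl)dimethylsilane
Conditions: TBSCl, imidazole, CH2Cl2, 0 °C to rt
Reagents that add atoms: tert-butyldimethylsilyl chloride, CC(C)(C)[Si](C)(C)Cl
Why: Imidazole-promoted silylation of a primary alcohol should leave the alkenyl bromide untouched.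

**Step 4**
Reactants: 6 (Z)-1-phenyldeca-1,9-diene; 9 trimethylaluminium; 8 (2-bromoallyloxy)(tert-butyl)dimethylsilane
Product: 12 tert-butyldimethyl{[(4R,11Z)-4-methyl-2-methylidene-12-phenyldodec-11-en-1-yl]oxy}silane, via alkyldimethylalane 10 (not isolated), via alkylzinc triflate 11 (not isolated)
Conditions: 9, (−)-dichlorobis(1-neomenthylindenyl)zirconium (5 mol %), [Al(CH3)O]n, CH2Cl2, 0 °C to rt; excess 9 and solvent removed in vacuo; Zn(OTf)2, DMF, 70 °C; then 8, Pd(PPh3)4 (5 mol %), rt to 50 °C
Reagents that add atoms: none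
Why: Methylaluminoxane generates a cationic methylzirconocene (tetravalent zirconium) that inserts the monosubstituted alkene of 6 with methyl going to the internal carbon (C8–CH3) and zirconium to the terminus, and exchange with Al(CH3)3 releases alane 10 (C7–Al) and regenerates the catalyst; after removal of excess Al(CH3)3, Zn(OTf)2 converts 10 into alkylzinc 11, which joins C7 to C6 by oxidative addition of the C–Br bond of 8 to zerovalent palladium, transmetalation and reductive elimination. The closest known reaction type is the one-flask zirconium-catalysed asymmetric carboalumination of 1-alkenes followed by palladium-catalysed alkenylation of the derived alkylmetal (Negishi coupling). No ring is closed. The single new stereocentre C8 is set as (R) by reagent control, the two 1-neomenthylindenyl ligands differentiating the alkene faces in the insertion, and the moderate enantioselectivity expected is made good by the diastereomer separation in step 6. The step needs site selectivity for the terminal over the internal alkene and regioselectivity for methyl delivery to the internal carbon, both secured by the steric demand of the zirconocene, which does not insert 1,2-disubstituted alkenes and places the metal on the primary carbon. The coupling should retain the Z-styrene geometry and leave the silyl ether intact.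

**Step 5**
Reactants: 12 tert-butyldimethyl{[(4R,11Z)-4-methyl-2-methylidene-12-phenyldodec-11-en-1-yl]oxy}silane
Product: 13 (4R,11Z)-4-methyl-2-methylidene-12-phenyldodec-11-en-1-ol
Conditions: camphorsulfonic acid (cat.), MeOH, 0 °C to rt
Reagents that add atoms: none
Why: Acid-catalysed methanolysis should cleave the primary silyl ether without affecting either alkene or C8.

**Step 6**
Reactants: 13 (4R,11Z)-4-methyl-2-methylidene-12-phenyldodec-11-en-1-ol
Product: 14 {(2R)-2-[(2R,9Z)-2-methyl-10-phenyldec-9-en-1-yl]oxiran-2-yl}methanol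
Conditions: Ti(OiPr)4 (10 mol %), D-(−)-diisopropyl tartrate (12 mol %), t-BuOOH (anhydrous, isooctane), 4 Å MS, CH2Cl2, −20 °C; preparative HPLC to remove the minor C6/C8 diastereomer
Reagents that add atoms: tert-butyl hydroperoxide, CC(C)(C)OO
Why: Sharpless asymmetric epoxidation with the D-(−)-tartrate should deliver oxygen to the face of the 2-substituted allyl alcohol that gives the (2R)-oxirane at C6; the isomers wrong at only C6 or only C8 are mutual enantiomers and diastereomers of 14, so removing that diastereomer should leave 14 in high enantiomeric purity.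

**Step 7**
Reactants: 14 {(2R)-2-[(2R,9Z)-2-methyl-10-phenyldec-9-en-1-yl]oxiran-2-yl}methanol
Product: 15 (2R,4R,11Z)-2,4-dimethyl-12-phenyldodec-11-ene-1,2-diol
Conditions: LiAlH4, THF, 0 °C
Reagents that add atoms: none
Why: Hydride opening of the epoxide (SN2) should occur at the unsubstituted oxirane carbon, which becomes the C6 methyl group, while the C6–O bond and hence the C6 configuration stay intact.

**Step 8**
Reactants: 15 (2R,4R,11Z)-2,4-dimethyl-12-phenyldodec-11-ene-1,2-diol
Product: 16 (2R,4R,11Z)-2-hydroxy-2,4-dimethyl-12-phenyldodec-11-en-1-yl 4-methylbenzenesulfonate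
Conditions: TsCl, Et3N, DMAP (cat.), CH2Cl2, 0 °C
Reagents that add atoms: 4-methylbenzenesulfonyl chloride, Cc1ccc(cc1)S(Cl)(=O)=O
Why: Selective tosylation should take the primary hydroxyl and leave the hindered tertiary one free.

**Step 9**
Reactants: 16 (2R,4R,11Z)-2-hydroxy-2,4-dimethyl-12-phenyldodec-11-en-1-yl 4-methylbenzenesulfonate
Product: 17 (2R)-2-methyl-2-[(2R,9Z)-2-methyl-10-phenyldec-9-en-1-yl]oxirane
Conditions: K2CO3, MeOH, rt
Reagents that add atoms: none
Why: Intramolecular Williamson etherification (3-exo-tet) by the tertiary alkoxide should displace the primary tosylate, so C6 keeps its configuration and C5 becomes the oxirane methylene.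

**Step 10**
Reactants: 17 (2R)-2-methyl-2-[(2R,9Z)-2-methyl-10-phenyldec-9-en-1-yl]oxirane
Product: 18 (2S,4R,11Z)-2-hydroperoxy-2,4-dimethyl-12-phenyldodec-11-en-1-ol
Conditions: H2O2 (anhydrous, in Et2O, dried over MgSO4), H3PMo12O40 (cat.), Et2O, 0 °C to rt
Reagents that add atoms: hydrogen peroxide, OO
Why: In this acid-catalysed perhydrolysis of a 2,2-disubstituted epoxide, H2O2 should attack the tertiary carbon of the activated oxirane from the side opposite the C–O bond (borderline SN2), inverting C6 to the (S) configuration of the target and freeing C5 as a primary alcohol.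

**Step 11**
Reactants: 18 (2S,4R,11Z)-2-hydroperoxy-2,4-dimethyl-12-phenyldodec-11-en-1-ol
Product: 20 (2S,4R,11Z)-2,4-dimethyl-12-phenyl-2-[(triethylsilyl)peroxy]dodec-11-en-1-ol, via sodium alkylperoxide 19 (not isolated)
Conditions: NaN(SiMe3)2 (1.0 equiv), THF, −78 °C; then Et3SiCl (1.0 equiv), −78 to −40 °C
Reagents that add atoms: chlorotriethylsilane, CC[Si](Cl)(CC)CC
Why: One equivalent of base should deprotonate only the hydroperoxide, which is three to four pKa units more acidic than the primary alcohol, and the resulting α-effect peroxide anion is O-silylated by the chlorosilane (silyl peroxide formation).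

**Step 12**
Reactants: 20 (2S,4R,11Z)-2,4-dimethyl-12-phenyl-2-[(triethylsilyl)peroxy]dodec-11-en-1-ol
Product: 21 (2S,4R,11Z)-2,4-dimethyl-12-phenyl-2-[(triethylsilyl)peroxy]dodec-11-enal
Conditions: Dess–Martin periodinane, NaHCO3, CH2Cl2, 0 °C to rt
Reagents that add atoms: none
Why: Dess–Martin oxidation under buffered, non-basic conditions should give the aldehyde with the silyl peroxide intact, and the quaternary C6 rules out epimerisation.

**Step 13**
Reactants: 21 (2S,4R,11Z)-2,4-dimethyl-12-phenyl-2-[(triethylsilyl)peroxy]dodec-11-enal; 22 diethyl (3-oxobutan-2-yl)phosphonate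
Product: 23 (3E,5S,7R,14Z)-3,5,7-trimethyl-15-phenyl-5-[(triethylsilyl)peroxy]pentadeca-3,14-dien-2-one
Conditions: NaH, THF, 0 °C to rt
Reagents that add atoms: none
Why: Horner–Wadsworth–Emmons olefination with the anion of the α-methyl β-ketophosphonate should give the trisubstituted enone with the acyl group trans to C6 (E).

**Step 14**
Reactants: 23 (3E,5S,7R,14Z)-3,5,7-trimethyl-15-phenyl-5-[(triethylsilyl)peroxy]pentadeca-3,14-dien-2-one
Product: 24 (3E,5S,7R,14Z)-5-hydroperoxy-3,5,7-trimethyl-15-phenylpentadeca-3,14-dien-2-one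
Conditions: HF·pyridine, pyridine, THF, 0 °C
Reagents that add atoms: none
Why: Buffered fluoride should cleave the Si–O bond of the silyl peroxide (desilylation), and the E geometry keeps the freed hydroperoxide from reaching the ketone.

**Step 15**
Reactants: 24 (3E,5S,7R,14Z)-5-hydroperoxy-3,5,7-trimethyl-15-phenylpentadeca-3,14-dien-2-one
Product: 26 (3S,4R,6S)-3,4,6-trimethyl-6-[(2R,9Z)-2-methyl-10-phenyldec-9-en-1-yl]-1,2-dioxan-3-ol, via open-chain hydroperoxy ketone 25 (not isolated)
Conditions: purified ene-reductase of the Old Yellow Enzyme family ((4R)-selective member chosen from a panel: OYE1 to OYE3, OPR1, YqjM, NCR, OYE1 W116 variants), NADP+ (cat.), D-glucose, glucose dehydrogenase, phosphate buffer pH 7 with 10% DMSO, 30 °C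
Reagents that add atoms: none
Why: In this biocatalytic asymmetric alkene reduction the reduced flavin delivers hydride to C5 and the active-site tyrosine protonates C4 in a trans addition, fixing C4 as (R) under enzyme control, after which the hydroperoxide adds to the C3 ketone (6-exo-trig hemiketalisation, O2–C3) to close ring A with C3 settling thermodynamically as (S), hydroxyl axial (anomeric effect) and methyl equatorial.

**Compound list**
1 | 9-bromonon-1-ene | C=CCCCCCCCBr | starting material
2 | triphenylphosphine | c1ccc(cc1)P(c1ccccc1)c1ccccc1 | starting material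
3 | (non-8-en-1-yl)triphenylphosphonium bromide | C=CCCCCCCC[P+](c1ccccc1)(c1ccccc1)c1ccccc1.[Br-] | intermediate
4 | benzaldehyde | O=Cc1ccccc1 | starting material
5 | (non-8-en-1-ylidene)triphenylphosphorane | C=CCCCCCCC=P(c1ccccc1)(c1ccccc1)c1ccccc1 | intermediate
6 | (Z)-1-phenyldeca-1,9-diene | C=CCCCCCC/C=C\c1ccccc1 | intermediate
7 | 2-bromoprop-2-en-1-ol | OCC(Br)=C | starting material
8 | (2-bromoallyloxy)(tert-butyl)dimethylsilane | C=C(Br)CO[Si](C)(C)C(C)(C)C | intermediate
9 | trimethylaluminium | C[Al](C)C | starting material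
10 | dimethyl[(2R,9Z)-2-methyl-10-phenyldec-9-en-1-yl]alumane | C[C@H](CCCCCC/C=C\c1ccccc1)C[Al](C)C | intermediate
11 | [(2R,9Z)-2-methyl-10-phenyldec-9-en-1-yl]zinc trifluoromethanesulfonate | C[C@H](CCCCCC/C=C\c1ccccc1)C[Zn]OS(=O)(=O)C(F)(F)F | intermediate
12 | tert-butyldimethyl{[(4R,11Z)-4-methyl-2-methylidene-12-phenyldodec-11-en-1-yl]oxy}silane | C[C@H](CCCCCC/C=C\c1ccccc1)CC(=C)CO[Si](C)(C)C(C)(C)C | intermediate
13 | (4R,11Z)-4-methyl-2-methylidene-12-phenyldodec-11-en-1-ol | C[C@H](CCCCCC/C=C\c1ccccc1)CC(=C)CO | intermediate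
14 | {(2R)-2-[(2R,9Z)-2-methyl-10-phenyldec-9-en-1-yl]oxiran-2-yl}methanol | C[C@H](CCCCCC/C=C\c1ccccc1)C[C@]1(CO1)CO | intermediate
15 | (2R,4R,11Z)-2,4-dimethyl-12-phenyldodec-11-ene-1,2-diol | C[C@H](CCCCCC/C=C\c1ccccc1)C[C@](O)(C)CO | intermediate
16 | (2R,4R,11Z)-2-hydroxy-2,4-dimethyl-12-phenyldodec-11-en-1-yl 4-methylbenzenesulfonate | C[C@H](CCCCCC/C=C\c1ccccc1)C[C@](O)(C)COS(=O)(=O)c1ccc(C)cc1 | intermediate
17 | (2R)-2-methyl-2-[(2R,9Z)-2-methyl-10-phenyldec-9-en-1-yl]oxirane | C[C@H](CCCCCC/C=C\c1ccccc1)C[C@]1(C)CO1 | intermediate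
18 | (2S,4R,11Z)-2-hydroperoxy-2,4-dimethyl-12-phenyldodec-11-en-1-ol | C[C@H](CCCCCC/C=C\c1ccccc1)C[C@@](OO)(C)CO | intermediate
19 | sodium (2S,4R,11Z)-1-hydroxy-2,4-dimethyl-12-phenyldodec-11-en-2-yl peroxide | C[C@H](CCCCCC/C=C\c1ccccc1)C[C@@](O[O-])(C)CO.[Na+] | intermediate
20 | (2S,4R,11Z)-2,4-dimethyl-12-phenyl-2-[(triethylsilyl)peroxy]dodec-11-en-1-ol | C[C@H](CCCCCC/C=C\c1ccccc1)C[C@@](OO[Si](CC)(CC)CC)(C)CO | intermediate
21 | (2S,4R,11Z)-2,4-dimethyl-12-phenyl-2-[(triethylsilyl)peroxy]dodec-11-enal | C[C@H](CCCCCC/C=C\c1ccccc1)C[C@@](OO[Si](CC)(CC)CC)(C)C=O | intermediate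
22 | diethyl (3-oxobutan-2-yl)phosphonate | CCOP(=O)(OCC)C(C)C(C)=O | starting material
23 | (3E,5S,7R,14Z)-3,5,7-trimethyl-15-phenyl-5-[(triethylsilyl)peroxy]pentadeca-3,14-dien-2-one | C[C@H](CCCCCC/C=C\c1ccccc1)C[C@@](OO[Si](CC)(CC)CC)(C)/C=C(\C)C(C)=O | intermediate
24 | (3E,5S,7R,14Z)-5-hydroperoxy-3,5,7-trimethyl-15-phenylpentadeca-3,14-dien-2-one | C[C@H](CCCCCC/C=C\c1ccccc1)C[C@@](OO)(C)/C=C(\C)C(C)=O | intermediate
25 | (3R,5S,7R,14Z)-5-hydroperoxy-3,5,7-trimethyl-15-phenylpentadec-14-en-2-one | C[C@H](CCCCCC/C=C\c1ccccc1)C[C@@](OO)(C)C[C@@H](C)C(C)=O | intermediate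
26 | (3S,4R,6S)-3,4,6-trimethyl-6-[(2R,9Z)-2-methyl-10-phenyldec-9-en-1-yl]-1,2-dioxan-3-ol | C[C@H](CCCCCC/C=C\c1ccccc1)C[C@@]1(C)C[C@@H](C)[C@@](C)(O)OO1 | target

Total step count: 15. Longest linear sequence: 14 steps (steps 1, 2 and 4 to 15, from 9-bromonon-1-ene).

**Steps most likely to fail**

Step 15. The enzyme may not bind the bulky, lipophilic hydroperoxy enone productively, may protonate C4 from the wrong face or unselectively, or its reduced flavin may cleave the O–O bond. The fallback sets out from 23 and gives up reagent control at C4. Catecholborane in THF at rt, which reduces s-cis-capable enones by conjugate addition and does not hydroborate the styrene, should give after hydrolysis of the boron enolate (5S,7R,14Z)-3,5,7-trimethyl-15-phenyl-5-[(triethylsilyl)peroxy]pentadec-14-en-2-one F1 as a mixture of epimers at the methyl-bearing carbon next to the ketone. HF·pyridine then frees the hydroperoxide, which should close to 26 and to its diastereomer (3R,4S,6S)-3,4,6-trimethyl-6-[(2R,9Z)-2-methyl-10-phenyldec-9-en-1-yl]-1,2-dioxan-3-ol F2. The two ring diastereomers are separated by chromatography; F2 is re-equilibrated at C4 through its open-chain ketone form with a catalytic amine base and separated again. The fallback comes back to the route at 26.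

Step 11. The silylation may not discriminate sufficiently between the peroxide anion and the neighbouring hydroxyl, or the silyl group may move from the peroxide oxygen to the alkoxide. The fallback sets out from 18 and silylates both oxygens (Et3SiOTf, 2,6-lutidine, CH2Cl2, −78 °C) to give triethyl{[(2S,4R,11Z)-2,4-dimethyl-12-phenyl-2-[(triethylsilyl)peroxy]dodec-11-en-1-yl]oxy}silane F3. Swern conditions ((COCl)2, DMSO, CH2Cl2, −78 to −40 °C, then Et3N) then cleave and oxidise only the primary triethylsilyl ether, whose oxygen is far more nucleophilic toward the chlorosulfonium reagent than the peroxide oxygens. This comes back to the route at 21 and bypasses 20.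

Step 4. Face selection in the methylzirconation may be too low for the later diastereomer separation to correct, and part of the alkylmetal may be lost by protodemetalation or β-hydride elimination during the aluminium–zinc–palladium relay. The fallback sets out from 6 and 9 and splits the one-flask sequence:
- Alane 10 is formed as before but oxidised with O2 to (2R,9Z)-2-methyl-10-phenyldec-9-en-1-ol F4.
- A lipase that acylates the (2S)-alcohol faster (Pseudomonas cepacia lipase, vinyl acetate) removes the minor enantiomer as (2S,9Z)-2-methyl-10-phenyldec-9-en-1-yl acetate F5.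
- Purified F4 is converted with I2, PPh3 and imidazole into [(1Z,9R)-10-iodo-9-methyldec-1-en-1-yl]benzene F6.
- Zinc insertion (Zn, LiCl, THF) gives iodo[(2R,9Z)-2-methyl-10-phenyldec-9-en-1-yl]zinc F7, and Negishi coupling with 8 under Pd(PPh3)4 comes back to the route at 12.

**Further compounds**
F1 | step 15 | (5S,7R,14Z)-3,5,7-trimethyl-15-phenyl-5-[(triethylsilyl)peroxy]pentadec-14-en-2-one (both C3 epimers) | C[C@H](CCCCCC/C=C\c1ccccc1)C[C@@](OO[Si](CC)(CC)CC)(C)CC(C)C(C)=O
F2 | step 15 | (3R,4S,6S)-3,4,6-trimethyl-6-[(2R,9Z)-2-methyl-10-phenyldec-9-en-1-yl]-1,2-dioxan-3-ol | C[C@H](CCCCCC/C=C\c1ccccc1)C[C@@]1(C)C[C@H](C)[C@](C)(O)OO1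
F3 | step 11 | triethyl{[(2S,4R,11Z)-2,4-dimethyl-12-phenyl-2-[(triethylsilyl)peroxy]dodec-11-en-1-yl]oxy}silane | C[C@H](CCCCCC/C=C\c1ccccc1)C[C@@](OO[Si](CC)(CC)CC)(C)CO[Si](CC)(CC)CC
F4 | step 4 | (2R,9Z)-2-methyl-10-phenyldec-9-en-1-ol | C[C@H](CCCCCC/C=C\c1ccccc1)CO
F5 | step 4 | (2S,9Z)-2-methyl-10-phenyldec-9-en-1-yl acetate | C[C@@H](CCCCCC/C=C\c1ccccc1)COC(C)=O
F6 | step 4 | [(1Z,9R)-10-iodo-9-methyldec-1-en-1-yl]benzene | C[C@H](CCCCCC/C=C\c1ccccc1)CI
F7 | step 4 | iodo[(2R,9Z)-2-methyl-10-phenyldec-9-en-1-yl]zinc | C[C@H](CCCCCC/C=C\c1ccccc1)C[Zn]I
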